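**Retrosynthetic overview**

- Target: (4R)-4-(3,4-dihydroxyphenyl)-6-[2-(3,4-dimethoxyphenyl)ethyl]-7-hydroxychroman-2-one. The C6 benzylic CH2 and the two catechol hydroxyls are unmasked last from an aryl ketone and two benzyl ethers.
- Feature used: ring A is a resorcinol with oxygen on C7 and C8a and hydrogen on C8, joined to the stereocentre C4 through C4a. The run C4a–C8a–C8–C7 is thus the γ-carbon, keto carbon, α-carbon and ester carbon of a 3-oxoester, and C4 with its CH2 neighbours C4a and C3 is the centre of a 3-arylglutarate whose two arms are enantiotopic.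
- Disconnections: C4a–C5 and C6–C7 (cycloaddition of a 1-benzyloxy-1,3-bis(silyloxy)diene with a terminal ynone, then aromatisation) and O1–C2 (lactonisation); C8a–C8 by malonate homologation of the glutarate half-ester; C4 by catalytic methanolysis of the meso anhydride.
- Ring order: ring A (carbocycle) first, the lactone ring second in the same operation; both outer aryl rings are bought.

Key step: step 8

Assumption: the quinine-derived catalyst is taken to open the meso anhydride to the (R)-half-ester; if the first run shows the opposite sense, its quinidine-derived pseudoenantiomer is used under the same conditions and nothing downstream changes.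

**Route**

Step 1
Reactants: 1 3,4-bis(benzyloxy)benzaldehyde; 2 ethyl acetoacetate
Product: 4 3-[3,4-bis(benzyloxy)phenyl]pentanedioic acid, via bis-adduct 3 (not isolated)
Conditions: 2 (2.2 equiv), piperidine (0.1 equiv), EtOH, rt; evaporate; 50% aq. NaOH–EtOH, reflux; conc. HCl to pH 1
Reagents that add atoms: sodium hydroxide, [Na+].[OH-]
Why: Piperidine-catalysed Knoevenagel condensation and Michael addition of a second acetoacetate give 3, and hot concentrated hydroxide then removes both acetyl groups by retro-Claisen cleavage and saponifies the esters, a classical route to 3-arylglutaric acids that leaves aryl benzyl ethers untouched; the product is achiral.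

Step 2
Reactants: 4 3-[3,4-bis(benzyloxy)phenyl]pentanedioic acid
Product: 5 4-[3,4-bis(benzyloxy)phenyl]oxane-2,6-dione (the 3-arylglutaric anhydride)
Conditions: Ac2O, reflux; evaporate; crystallise from toluene–heptane
Reagents that add atoms: none
Why: Cyclodehydration of a 1,5-diacid with acetic anhydride should give the six-membered cyclic anhydride, an achiral compound with two enantiotopic carbonyl groups.

Step 3
Reactants: 5 4-[3,4-bis(benzyloxy)phenyl]oxane-2,6-dione
Product: 6 (3R)-3-[3,4-bis(benzyloxy)phenyl]-5-methoxy-5-oxopentanoic acid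
Conditions: MeOH (10 equiv), quinine-derived 9-amino(9-deoxy)epiquinine 3,5-bis(trifluoromethyl)benzenesulfonamide (10 mol%), MTBE (0.02 M), rt; dilute HCl wash
Reagents that add atoms: methanol, CO
Why: Cinchona-catalysed enantioselective alcoholysis (desymmetrisation) of a 3-arylglutaric anhydride, in which the quinuclidine nitrogen acts as general base for methanol while the sulfonamide N–H binds one of the two enantiotopic carbonyls, so that one arm is opened selectively and the configuration of the future C4 is set by the catalyst.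

Step 4
Reactants: 6 (3R)-3-[3,4-bis(benzyloxy)phenyl]-5-methoxy-5-oxopentanoic acid; 7 3-(benzyloxy)-3-oxopropanoic acid (monobenzyl malonate)
Product: 10 1-benzyl 7-methyl (5R)-5-[3,4-bis(benzyloxy)phenyl]-3-oxoheptanedioate, via acyl imidazolide 8 (not isolated), via magnesium benzyl malonate 9 (not isolated)
Conditions: 6, CDI (1.1 equiv), THF, rt; separately 7 (2.2 equiv), Mg(OEt)2 (1.1 equiv), THF, rt, then evaporate; combine in THF, rt to 40 °C; 1 M HCl
Reagents that add atoms: none
Why: Masamune–Brooks homologation, in which the acyl imidazolide C-acylates the magnesium malonate half-ester and decarboxylation gives the benzyl 3-oxoester under near-neutral conditions that neither re-close the anhydride nor touch the methyl ester, so the stereocentre (β to both carbonyls, not enolisable) is carried unchanged.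

Step 5
Reactants: 10 1-benzyl 7-methyl (5R)-5-[3,4-bis(benzyloxy)phenyl]-3-oxoheptanedioate
Product: 11 methyl (3S,4Z)-7-(benzyloxy)-3-[3,4-bis(benzyloxy)phenyl]-5,7-bis(trimethylsilyloxy)hepta-4,6-dienoate (geometry at C6=C7 not defined and without consequence)
Conditions: Me3SiOTf (2.3 equiv), Et3N (2.6 equiv), Et2O, 0 °C to rt; separate the ammonium salt, evaporate, extract into pentane under Ar; used crude at once
Reagents that add atoms: trimethylsilyl trifluoromethanesulfonate, C[Si](C)(C)OS(=O)(=O)C(F)(F)F
Why: Soft enolisation with Me3SiOTf and Et3N silylates a 3-oxoester twice (enol ether first, then γ-deprotonation of the O-silylated vinylogous ester), as known for acetoacetates, much faster than an isolated methyl ester reacts, and should give mainly the 4Z enol ether that the cycloaddition needs.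

Step 6
Reactants: 12 (3,4-dimethoxyphenyl)acetic acid
Product: 13 2-(3,4-dimethoxyphenyl)-N-methoxy-N-methylacetamide
Conditions: MeNH(OMe)·HCl (1.2 equiv), EDC·HCl (1.2 equiv), Et3N (2.5 equiv), DMAP (0.1 equiv), CH2Cl2, 0 °C to rt
Reagents that add atoms: N,O-dimethylhydroxylamine hydrochloride, CNOC.Cl
Why: Carbodiimide amide coupling of an unhindered arylacetic acid should give the Weinreb amide without complication.

Step 7
Reactants: 13 2-(3,4-dimethoxyphenyl)-N-methoxy-N-methylacetamide
Product: 14 1-(3,4-dimethoxyphenyl)but-3-yn-2-one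
Conditions: HC≡CMgBr (0.5 M in THF, 2.0 equiv), THF, −78 to 0 °C; inverse quench into cold 1 M aq. NaHSO4; used soon, stored cold
Reagents that add atoms: ethynylmagnesium bromide, C#C[Mg]Br
Why: Weinreb ketone synthesis, in which the chelated tetrahedral adduct stops at mono-addition and the inverse acidic quench keeps the liberated N,O-dimethylhydroxylamine protonated so that it cannot add to the terminal ynone.

Step 8
Reactants: 11 methyl (3S,4Z)-7-(benzyloxy)-3-[3,4-bis(benzyloxy)phenyl]-5,7-bis(trimethylsilyloxy)hepta-4,6-dienoate; 14 1-(3,4-dimethoxyphenyl)but-3-yn-2-one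
Product: 17 (4R)-4-[3,4-bis(benzyloxy)phenyl]-6-[(3,4-dimethoxyphenyl)acetyl]-7-hydroxychroman-2-one, via cycloadduct 15 (not isolated), via resorcinol ester 16 (not isolated)
Conditions: 14 (1.5 equiv), toluene, rt to 60 °C; then 1 M HCl–THF, rt; then TsOH·H2O (0.1 equiv), toluene, 80 °C
Reagents that add atoms: none
Why: The electron-rich diene 11 (largest HOMO coefficient at the enol-ether terminus C4a) and the ynone 14 (largest LUMO coefficient at the terminal carbon C5) should combine in a thermal normal-demand Diels–Alder reaction, or its asynchronous Mukaiyama–Michael/ring-closure limit, forming C4a–C5 and C6–C7 to give the 1,4-cyclohexadiene 15 with a mixed ketal at C7. Dilute acid removes the silyl groups and the ketal expels benzyl alcohol, so 15 aromatises to resorcinol 16; the closest known reaction is the cycloaddition–aromatisation of 1-alkoxy-1,3-bis(silyloxy)-1,3-dienes with alkynones to 4-acylresorcinols. Ring A thus closes as a six-membered carbocycle by [4+2] cycloaddition, and the lactone closes afterwards by 6-exo-trig acyl substitution at the methyl ester carbon C2 by the C8a phenol with loss of methanol, driven by warming with TsOH. No stereocentre is created: the two sp3 ring carbons of 15 are flattened on aromatisation, and C4, set in step 3, is not α to a carbonyl and is not touched. The step needs one regiochemistry, the acyl group on C6 next to the C7 oxygen, which the matched polarisation of the two partners secures; only the C8a hydroxyl is ortho to the propanoate chain, so the lactone can form in one way, and the 4Z geometry of 11 keeps the C4 substituent outside the s-cis diene. Should silanol be lost at C7 in place of benzyl alcohol, the benzyl ether left there falls in step 9.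

Step 9
Reactants: 17 (4R)-4-[3,4-bis(benzyloxy)phenyl]-6-[(3,4-dimethoxyphenyl)acetyl]-7-hydroxychroman-2-one
Product: 18 (4R)-4-(3,4-dihydroxyphenyl)-6-[2-(3,4-dimethoxyphenyl)ethyl]-7-hydroxychroman-2-one
Conditions: H2 (4 bar), 10% Pd/C, EtOAc–AcOH (4:1), conc. HCl (0.1 equiv), rt to 40 °C; filter under N2
Reagents that add atoms: none
Why: Catalytic hydrogenolysis, in which under acid the aryl ketone, activated by the ortho C7 hydroxyl, is reduced through its benzylic carbinol to CH2 while both benzyl ethers are cleaved; the non-nucleophilic medium keeps the aryl lactone closed, and C4 has no C–O bond to cleave, so its configuration is retained.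

**Compound list**

1 | 3,4-bis(benzyloxy)benzaldehyde | O=Cc1ccc(OCc2ccccc2)c(OCc2ccccc2)c1 | starting material
2 | ethyl acetoacetate | CCOC(=O)CC(C)=O | starting material
3 | diethyl 2,4-diacetyl-3-[3,4-bis(benzyloxy)phenyl]pentanedioate (bis-adduct, stereoisomer mixture) | CCOC(=O)C(C(C)=O)C(c1ccc(OCc2ccccc2)c(OCc2ccccc2)c1)C(C(C)=O)C(=O)OCC | intermediate
4 | 3-[3,4-bis(benzyloxy)phenyl]pentanedioic acid | OC(=O)CC(CC(=O)O)c1ccc(OCc2ccccc2)c(OCc2ccccc2)c1 | intermediate
5 | 4-[3,4-bis(benzyloxy)phenyl]oxane-2,6-dione | O=C1CC(CC(=O)O1)c1ccc(OCc2ccccc2)c(OCc2ccccc2)c1 | intermediate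
6 | (3R)-3-[3,4-bis(benzyloxy)phenyl]-5-methoxy-5-oxopentanoic acid | COC(=O)C[C@@H](CC(=O)O)c1ccc(OCc2ccccc2)c(OCc2ccccc2)c1 | intermediate
7 | 3-(benzyloxy)-3-oxopropanoic acid (monobenzyl malonate) | OC(=O)CC(=O)OCc1ccccc1 | starting material
8 | methyl (3R)-3-[3,4-bis(benzyloxy)phenyl]-5-(imidazol-1-yl)-5-oxopentanoate (acyl imidazolide) | COC(=O)C[C@@H](CC(=O)n1ccnc1)c1ccc(OCc2ccccc2)c(OCc2ccccc2)c1 | intermediate
9 | magnesium bis[3-(benzyloxy)-3-oxopropanoate] | [Mg+2].[O-]C(=O)CC(=O)OCc1ccccc1.[O-]C(=O)CC(=O)OCc1ccccc1 | intermediate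
10 | 1-benzyl 7-methyl (5R)-5-[3,4-bis(benzyloxy)phenyl]-3-oxoheptanedioate | COC(=O)C[C@@H](CC(=O)CC(=O)OCc1ccccc1)c1ccc(OCc2ccccc2)c(OCc2ccccc2)c1 | intermediate
11 | methyl (3S,4Z)-7-(benzyloxy)-3-[3,4-bis(benzyloxy)phenyl]-5,7-bis(trimethylsilyloxy)hepta-4,6-dienoate | COC(=O)C[C@@H](/C=C(\O[Si](C)(C)C)C=C(O[Si](C)(C)C)OCc1ccccc1)c1ccc(OCc2ccccc2)c(OCc2ccccc2)c1 | intermediate
12 | (3,4-dimethoxyphenyl)acetic acid | COc1ccc(CC(=O)O)cc1OC | starting material
13 | 2-(3,4-dimethoxyphenyl)-N-methoxy-N-methylacetamide | COc1ccc(CC(=O)N(C)OC)cc1OC | intermediate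
14 | 1-(3,4-dimethoxyphenyl)but-3-yn-2-one | COc1ccc(CC(=O)C#C)cc1OC | intermediate
15 | methyl (3S)-3-[3,4-bis(benzyloxy)phenyl]-3-{4-(benzyloxy)-5-[(3,4-dimethoxyphenyl)acetyl]-2,4-bis(trimethylsilyloxy)cyclohexa-2,5-dien-1-yl}propanoate (ring centres as a mixture) | COC(=O)C[C@@H](C1C=C(C(=O)Cc2ccc(OC)c(OC)c2)C(OCc2ccccc2)(O[Si](C)(C)C)C=C1O[Si](C)(C)C)c1ccc(OCc2ccccc2)c(OCc2ccccc2)c1 | intermediate
16 | methyl (3R)-3-[3,4-bis(benzyloxy)phenyl]-3-{5-[(3,4-dimethoxyphenyl)acetyl]-2,4-dihydroxyphenyl}propanoate | COC(=O)C[C@@H](c1cc(C(=O)Cc2ccc(OC)c(OC)c2)c(O)cc1O)c1ccc(OCc2ccccc2)c(OCc2ccccc2)c1 | intermediate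
17 | (4R)-4-[3,4-bis(benzyloxy)phenyl]-6-[(3,4-dimethoxyphenyl)acetyl]-7-hydroxychroman-2-one | COc1ccc(CC(=O)c2cc3c(cc2O)OC(=O)C[C@@H]3c2ccc(OCc3ccccc3)c(OCc3ccccc3)c2)cc1OC | intermediate
18 | (4R)-4-(3,4-dihydroxyphenyl)-6-[2-(3,4-dimethoxyphenyl)ethyl]-7-hydroxychroman-2-one | COc1ccc(CCc2cc3c(cc2O)OC(=O)C[C@@H]3c2ccc(O)c(O)c2)cc1OC | target

**Step count**

Total: 9 steps. Longest linear sequence: 7 steps (1, 2, 3, 4, 5, 8, 9); steps 6 and 7 make the ynone branch.

**Steps most likely to fail**

Step 8 (key step). The cycloaddition may be slow or unselective at the hindered, substituted diene terminus, since an E enol ether cannot reach the reactive conformation. The acidic CH2 of the ynone may protodesilylate the diene. Acid-promoted retro-Friedel–Crafts opening during lactonisation may erode the C4 configuration. The fallback leaves the ring-A construction, sets the stereocentre by conjugate arylation of a preformed coumarin, and also bypasses step 5. It sets out from 12. Acylation of commercial resorcinol with 12 in BF3·OEt2 at 85 °C should give 1-(2,4-dihydroxyphenyl)-2-(3,4-dimethoxyphenyl)ethanone F1. Et3SiH in CF3CO2H should reduce the ketone to 4-[2-(3,4-dimethoxyphenyl)ethyl]benzene-1,3-diol F2. Pechmann-type annulation with ethyl propiolate and ZnCl2 (dioxane, 100 °C) should give 6-[2-(3,4-dimethoxyphenyl)ethyl]-7-hydroxy-2H-chromen-2-one F3. BnBr and K2CO3 in DMF should give 7-(benzyloxy)-6-[2-(3,4-dimethoxyphenyl)ethyl]-2H-chromen-2-one F4. Hayashi–Miyaura 1,4-addition of commercial 3,4-bis(benzyloxy)phenylboronic acid with Rh(acac)(C2H4)2 and (R)-SEGPHOS (dioxane–H2O, 60 °C) should give (4R)-7-(benzyloxy)-4-[3,4-bis(benzyloxy)phenyl]-6-[2-(3,4-dimethoxyphenyl)ethyl]chroman-2-one F5. The ligand hand is the one expected to give (R)-4-phenylchroman-2-one from coumarin, which has the same priority order at C4; the (S)-ligand is used if the sense proves opposite. Hydrogenolysis (H2, Pd/C, EtOAc) removes the three benzyl groups and the fallback comes back to the route at 18.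

Step 9. The hydrogenolysis may stall at the benzylic carbinol, or the acid needed for the C–O cleavage may open or transesterify the aryl lactone. The fallback separates the two reductions and sets out from 17. Ionic hydrogenation with Et3SiH (3 equiv) and CF3CO2H in CH2Cl2 at 0 °C to rt should reduce the ortho-hydroxyaryl ketone to (4R)-4-[3,4-bis(benzyloxy)phenyl]-6-[2-(3,4-dimethoxyphenyl)ethyl]-7-hydroxychroman-2-one F6. Neutral hydrogenolysis (H2, 1 atm, Pd/C, EtOAc–THF, rt) then removes the benzyl ethers and comes back to the route at 18.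

Step 3. Enantioselectivity may be insufficient because the poorly soluble anhydride forces a more polar medium in which the uncatalysed methanolysis competes, and the sense of induction may be opposite to the one assumed. The fallback replaces asymmetric catalysis by resolution and sets out from 5. Heating 5 in MeOH should give racemic 3-[3,4-bis(benzyloxy)phenyl]-5-methoxy-5-oxopentanoic acid F7. This is resolved by preparative chromatography on an amylose tris(3,5-dimethylphenylcarbamate) phase, and the (R)-enantiomer comes back to the route at 6. The unwanted enantiomer is returned to the pool by saponification with LiOH to diacid 4 and repetition of step 2.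

**Further compounds**

F1 | step 8 | 1-(2,4-dihydroxyphenyl)-2-(3,4-dimethoxyphenyl)ethanone | COc1ccc(CC(=O)c2ccc(O)cc2O)cc1OC
F2 | step 8 | 4-[2-(3,4-dimethoxyphenyl)ethyl]benzene-1,3-diol | COc1ccc(CCc2ccc(O)cc2O)cc1OC
F3 | step 8 | 6-[2-(3,4-dimethoxyphenyl)ethyl]-7-hydroxy-2H-chromen-2-one | COc1ccc(CCc2cc3ccc(=O)oc3cc2O)cc1OC
F4 | step 8 | 7-(benzyloxy)-6-[2-(3,4-dimethoxyphenyl)ethyl]-2H-chromen-2-one | COc1ccc(CCc2cc3ccc(=O)oc3cc2OCc2ccccc2)cc1OC
F5 | step 8 | (4R)-7-(benzyloxy)-4-[3,4-bis(benzyloxy)phenyl]-6-[2-(3,4-dimethoxyphenyl)ethyl]chroman-2-one | COc1ccc(CCc2cc3c(cc2OCc2ccccc2)OC(=O)C[C@@H]3c2ccc(OCc3ccccc3)c(OCc3ccccc3)c2)cc1OC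
F6 | step 9 | (4R)-4-[3,4-bis(benzyloxy)phenyl]-6-[2-(3,4-dimethoxyphenyl)ethyl]-7-hydroxychroman-2-one | COc1ccc(CCc2cc3c(cc2O)OC(=O)C[C@@H]3c2ccc(OCc3ccccc3)c(OCc3ccccc3)c2)cc1OC
F7 | step 3 | racemic 3-[3,4-bis(benzyloxy)phenyl]-5-methoxy-5-oxopentanoic acid | COC(=O)CC(CC(=O)O)c1ccc(OCc2ccccc2)c(OCc2ccccc2)c1
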